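Target ⇐ H2/Pd–C and fluoride deprotection ⇐ LiBH4 release of the 1,3-diol ⇐ Evans syn-aldol between the ring B C5 aldehyde and the boron enolate of the (S)-4-benzyloxazolidinone imide of O-benzylhomovanillic acid (ring C); this one C–C bond sets both side-chain centres.
C5 aldehyde ⇐ C5 bromide by Br–Li exchange and DMF, after the C3 ester has been reduced to the C9 alcohol and silylated.
Dihydrofuran ring ⇐ achiral ring B aryl diazoacetate. The feature used: C2 is a benzylic ether CH (bonded to O1 and ring A) standing 1,5 to C3, and C3 carries ring B and the ester-level carbon C9; a rhodium carbene at C3 inserts into a C2–H bond and forms C2–C3.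
Diazo ester ⇐ tosylhydrazone ⇐ aryl glyoxylate ⇐ aryl iodide (I–Mg exchange, dimethyl oxalate) ⇐ Mitsunobu ether of 4-bromo-2-iodo-6-methoxyphenol with O-benzylvanillyl alcohol.
Ring order: rings A, B and C are bought; the dihydrofuran (O1, C2, C3, C3a, C7a) is the only ring made, in step 7.

Key step: step 7

Labels: dihydrobenzofuran O1, C2, C3, C3a, C4–C7, C7a; ring A = aryl on C2; ring B = fused benzene; ring C = aryl of the side chain; C9 = CH2OH carbon on C3; Cα = carbinol carbon on C5; Cβ = its neighbour bearing ring C; Ar = 4-(benzyloxy)-3-methoxyphenyl.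
Assumption: for the parent 2-benzyloxyphenyl diazoacetates the (S)-tert-leucinate catalyst is taken to give the (2R) ring, so its mirror image Rh2(R-PTTL)4 is written for the (2S) series; if a test insertion shows the opposite sense, the antipodal catalyst is used and nothing else changes.

Step 1
Reactants: 1 4-bromo-2-methoxyphenol
Product: 2 4-bromo-2-iodo-6-methoxyphenol
Conditions: NIS, TsOH·H2O (cat.), MeCN, 0 °C → rt
Reagents that add atoms: N-iodosuccinimide, O=C1CCC(=O)N1I
Why: Electrophilic aromatic iodination, in which the hydroxyl group is the strongest director and its para position is blocked by bromine, so iodine should enter the one free ortho position.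

Step 2
Reactants: 3 4-(benzyloxy)-3-methoxybenzaldehyde
Product: 4 [4-(benzyloxy)-3-methoxyphenyl]methanol
Conditions: NaBH4, MeOH/THF, 0 °C
Reagents that add atoms: none
Why: Borohydride reduction of an aromatic aldehyde to the benzylic alcohol, which leaves the benzyl and methyl ethers untouched.

Step 3
Reactants: 2 4-bromo-2-iodo-6-methoxyphenol; 4 [4-(benzyloxy)-3-methoxyphenyl]methanol
Product: 5 2-(ArCH2O)-5-bromo-1-iodo-3-methoxybenzene
Conditions: PPh3, DIAD, THF, 0 °C → rt
Reagents that add atoms: none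
Why: Mitsunobu etherification, in which the acidic halogenated phenol is a good pronucleophile and the primary electron-rich benzylic alcohol is displaced easily, so that the unstable 4-alkoxybenzyl halide is avoided and no acid meets the acid-labile benzylic aryl ether.

Step 4
Reactants: 5 2-(ArCH2O)-5-bromo-1-iodo-3-methoxybenzene
Product: 7 methyl 2-[2-(ArCH2O)-5-bromo-3-methoxyphenyl]-2-oxoacetate, via arylmagnesium chloride 6 (not isolated)
Conditions: i-PrMgCl·LiCl, THF, −40 °C; then cannulated into dimethyl oxalate (3 equiv), THF, −78 °C; H2O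
Reagents that add atoms: dimethyl oxalate, COC(=O)C(=O)OC
Why: Iodine–magnesium exchange is far faster at the aryl iodide (helped by the ortho alkoxy group) than at the aryl bromide, and inverse addition of the arylmagnesium to excess dimethyl oxalate at low temperature should stop after one acyl substitution at the aryl glyoxylate.

Step 5
Reactants: 7 methyl 2-[2-(ArCH2O)-5-bromo-3-methoxyphenyl]-2-oxoacetate
Product: 8 methyl 2-[2-(ArCH2O)-5-bromo-3-methoxyphenyl]-2-(2-tosylhydrazinylidene)acetate (E/Z mixture)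
Conditions: TsNHNH2, MeOH, 60 °C
Reagents that add atoms: p-toluenesulfonyl hydrazide, Cc1ccc(S(=O)(=O)NN)cc1
Why: Hydrazone condensation at the electrophilic keto carbonyl of the alpha-keto ester needs no added acid, so the acid-labile ether should survive.

Step 6
Reactants: 8 methyl 2-[2-(ArCH2O)-5-bromo-3-methoxyphenyl]-2-(2-tosylhydrazinylidene)acetate
Product: 9 methyl 2-[2-(ArCH2O)-5-bromo-3-methoxyphenyl]-2-diazoacetate
Conditions: DBU, CH2Cl2, 0 °C → rt
Reagents that add atoms: none
Why: Bamford–Stevens-type elimination, in which deprotonation of the sulfonyl hydrazone N–H and loss of p-toluenesulfinate gives the stabilised aryl diazoacetate at room temperature.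

Step 7
Reactants: 9 methyl 2-[2-(ArCH2O)-5-bromo-3-methoxyphenyl]-2-diazoacetate
Product: 11 methyl (2S,3S)-2-Ar-5-bromo-7-methoxy-2,3-dihydro-1-benzofuran-3-carboxylate (trans), via cis ester 10 (not isolated)
Conditions: Rh2(R-PTTL)4 [dirhodium tetrakis(N-phthaloyl-(R)-tert-leucinate)] (1 mol %), toluene, −60 °C; then NaOMe (0.3 equiv), MeOH, 0 °C → rt
Reagents that add atoms: none
Why: Loss of N2 from 9 on the dirhodium tetracarboxylate gives a donor/acceptor rhodium carbene at C3, which takes a C2–H bond of the O1–CH2–ring A ether in a concerted, asynchronous three-centre insertion with hydride-transfer character, the positive charge growing at C2 being stabilised by O1 and by electron-rich ring A. The closest known reaction type is the Rh2(PTTL)4-catalysed intramolecular C–H insertion of methyl 2-(2-benzyloxyphenyl)-2-diazoacetates, which gives cis-2-aryl-2,3-dihydrobenzofuran-3-carboxylates. The dihydrofuran ring closes by 1,5-insertion, that is by forming C2–C3 across the chain C3–C3a–C7a–O1–C2 through a five-membered transition state. C2 is set by the catalyst, whose chiral wall of four phthalimido tert-leucinate ligands should let the carbene reach only one of the two enantiotopic hydrogens of the OCH2 group; C3 is first set kinetically cis to ring A (10) and is then equilibrated through the ester enolate by catalytic NaOMe to the more stable trans ester 11, which cannot touch C2. The step needs site selectivity (the 1,5 relationship and the double activation of the C2–H bonds secure it, since the benzyl CH2 of the phenol protection is out of reach and the aryl bromide and methoxy groups are inert to the carbene), suppression of carbene dimerisation (low temperature, dilute solution) and enantiotopic selection (catalyst).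

Step 8
Reactants: 11 methyl (2S,3S)-2-Ar-5-bromo-7-methoxy-2,3-dihydro-1-benzofuran-3-carboxylate
Product: 12 [(2S,3R)-2-Ar-5-bromo-7-methoxy-2,3-dihydro-1-benzofuran-3-yl]methanol
Conditions: LiBH4, THF, MeOH (1 equiv), 0 °C → rt
Reagents that add atoms: none
Why: Borohydride reduction of the methyl ester to the primary alcohol spares the aryl bromide and the ethers and removes the acidic C3–H, so the trans ring is configurationally fixed from here on (the C3 descriptor changes from S to R only through the priority change).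

Step 9
Reactants: 12 [(2S,3R)-2-Ar-5-bromo-7-methoxy-2,3-dihydro-1-benzofuran-3-yl]methanol
Product: 13 tert-butyl{[(2S,3R)-2-Ar-5-bromo-7-methoxy-2,3-dihydro-1-benzofuran-3-yl]methoxy}dimethylsilane
Conditions: TBSCl, imidazole, DMF, rt
Reagents that add atoms: tert-butyldimethylsilyl chloride, CC(C)(C)[Si](C)(C)Cl
Why: Silylation of the primary alcohol gives an ether that should withstand the organolithium, the boron triflate and the borohydride of the following steps.

Step 10
Reactants: 13 tert-butyl{[(2S,3R)-2-Ar-5-bromo-7-methoxy-2,3-dihydro-1-benzofuran-3-yl]methoxy}dimethylsilane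
Product: 15 (2S,3R)-2-Ar-3-{[(tert-butyldimethylsilyl)oxy]methyl}-7-methoxy-2,3-dihydro-1-benzofuran-5-carbaldehyde, via aryllithium 14 (not isolated)
Conditions: n-BuLi, THF, −78 °C; then DMF, −78 → 0 °C; H2O
Reagents that add atoms: N,N-dimethylformamide, CN(C)C=O
Why: Bromine–lithium exchange at −78 °C is faster than deprotonation at the benzylic C2–H, and the aryllithium is formylated by DMF (Bouveault aldehyde synthesis).

Step 11
Reactants: 16 homovanillic acid
Product: 17 2-[4-(benzyloxy)-3-methoxyphenyl]acetic acid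
Conditions: BnBr (1.2 equiv), KOH (2.5 equiv), EtOH/H2O, reflux; then aq HCl
Reagents that add atoms: benzyl bromide, BrCc1ccccc1
Why: Williamson etherification of the dianion, in which the phenoxide is the better nucleophile in the protic medium and any benzyl ester formed is saponified by the excess hydroxide.

Step 12
Reactants: 17 2-[4-(benzyloxy)-3-methoxyphenyl]acetic acid; 18 (4S)-4-benzyl-1,3-oxazolidin-2-one
Product: 20 (4S)-4-benzyl-3-(2-Ar-acetyl)-1,3-oxazolidin-2-one, via mixed pivalic anhydride 19 (not isolated)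
Conditions: PivCl, Et3N, THF, −20 °C; then LiCl, 18, −20 °C → rt
Reagents that add atoms: none
Why: N-acylation of the oxazolidinone through the mixed pivalic anhydride with LiCl/Et3N activation is the standard mild method for arylacetic acids and avoids ketene formation from an acid chloride.

Step 13
Reactants: 20 (4S)-4-benzyl-3-(2-Ar-acetyl)-1,3-oxazolidin-2-one; 15 (2S,3R)-2-Ar-3-{[(tert-butyldimethylsilyl)oxy]methyl}-7-methoxy-2,3-dihydro-1-benzofuran-5-carbaldehyde
Product: 23 (4S)-4-benzyl-3-[(2S,3S)-2-Ar-3-hydroxy-3-{(2S,3R)-2-Ar-3-[(tert-butyldimethylsilyloxy)methyl]-7-methoxy-2,3-dihydro-1-benzofuran-5-yl}propanoyl]-1,3-oxazolidin-2-one, via boron enolate 21 (not isolated), via boron aldolate 22 (not isolated)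
Conditions: Bu2BOTf, i-Pr2NEt, CH2Cl2, −78 → 0 °C; then 15, −78 → −20 °C; then pH 7 buffer, MeOH, 30% H2O2, 0 °C
Reagents that add atoms: none
Why: Evans syn-aldol, in which the Z-dibutylboron enolate reacts through a closed Zimmerman–Traxler chair with the auxiliary carbonyl turned away from the enolate oxygen and the 4-benzyl group blocking one enolate face, so that the (S)-auxiliary should set both new centres as (2S,3S) (Cα S and Cβ R of the target), while the distant ring centres of 15 have no influence.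

Step 14
Reactants: 23 aldol adduct
Product: 24 (1S,2R)-2-Ar-1-{(2S,3R)-2-Ar-3-[(tert-butyldimethylsilyloxy)methyl]-7-methoxy-2,3-dihydro-1-benzofuran-5-yl}propane-1,3-diol
Conditions: LiBH4, THF, H2O (1 equiv), 0 °C
Reagents that add atoms: none
Why: Reductive cleavage of the N-acyl oxazolidinone by hydride attack at the exocyclic carbonyl gives the 1,3-diol and frees the auxiliary, and at 0 °C it should outrun retro-aldol; no stereocentre is touched (the Cβ descriptor changes from S to R by priority only).

Step 15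
Reactants: 24 silyl-protected diol
Product: 25 (1S,2R)-2-Ar-1-[(2S,3R)-2-Ar-3-(hydroxymethyl)-7-methoxy-2,3-dihydro-1-benzofuran-5-yl]propane-1,3-diol
Conditions: TBAF, THF, 0 °C → rt
Reagents that add atoms: none
Why: Fluoride-induced desilylation works without acid, which the p-alkoxybenzylic alcohol at Cα would not tolerate because it ionises easily.

Step 16
Reactants: 25 dibenzyl triol
Product: 26 (1S,2R)-1-[(2S,3R)-2-(4-hydroxy-3-methoxyphenyl)-3-(hydroxymethyl)-7-methoxy-2,3-dihydro-1-benzofuran-5-yl]-2-(4-hydroxy-3-methoxyphenyl)propane-1,3-diol (target)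
Conditions: H2 (1 atm), 10% Pd/C, EtOAc/MeOH, rt, stopped after uptake of two equivalents
Reagents that add atoms: none
Why: Catalytic hydrogenolysis of the two aryl benzyl ethers under neutral conditions is much faster than cleavage of the benzylic C–OH at Cα or of the C2–O1 bond, so both phenols should be freed without further reduction.

Compound list
1 | 4-bromo-2-methoxyphenol | COc1cc(Br)ccc1O | starting material
2 | 4-bromo-2-iodo-6-methoxyphenol | COc1cc(Br)cc(I)c1O | intermediate
3 | 4-(benzyloxy)-3-methoxybenzaldehyde | COc1cc(C=O)ccc1OCc1ccccc1 | starting material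
4 | [4-(benzyloxy)-3-methoxyphenyl]methanol | COc1cc(CO)ccc1OCc1ccccc1 | intermediate
5 | 2-{[4-(benzyloxy)-3-methoxyphenyl]methoxy}-5-bromo-1-iodo-3-methoxybenzene | COc1cc(COc2c(OC)cc(Br)cc2I)ccc1OCc1ccccc1 | intermediate
6 | (2-{[4-(benzyloxy)-3-methoxyphenyl]methoxy}-5-bromo-3-methoxyphenyl)magnesium chloride | COc1cc(COc2c(OC)cc(Br)cc2[Mg]Cl)ccc1OCc1ccccc1 | intermediate
7 | methyl 2-(2-{[4-(benzyloxy)-3-methoxyphenyl]methoxy}-5-bromo-3-methoxyphenyl)-2-oxoacetate | COc1cc(COc2c(OC)cc(Br)cc2C(=O)C(=O)OC)ccc1OCc1ccccc1 | intermediate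
8 | methyl 2-(2-{[4-(benzyloxy)-3-methoxyphenyl]methoxy}-5-bromo-3-methoxyphenyl)-2-[2-(4-methylbenzenesulfonyl)hydrazinylidene]acetate | COc1cc(COc2c(OC)cc(Br)cc2C(=NNS(=O)(=O)c2ccc(C)cc2)C(=O)OC)ccc1OCc1ccccc1 | intermediate
9 | methyl 2-(2-{[4-(benzyloxy)-3-methoxyphenyl]methoxy}-5-bromo-3-methoxyphenyl)-2-diazoacetate | COc1cc(COc2c(OC)cc(Br)cc2C(=[N+]=[N-])C(=O)OC)ccc1OCc1ccccc1 | intermediate
10 | methyl (2S,3R)-2-[4-(benzyloxy)-3-methoxyphenyl]-5-bromo-7-methoxy-2,3-dihydro-1-benzofuran-3-carboxylate (cis) | COc1cc([C@H]2Oc3c(OC)cc(Br)cc3[C@H]2C(=O)OC)ccc1OCc1ccccc1 | intermediate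
11 | methyl (2S,3S)-2-[4-(benzyloxy)-3-methoxyphenyl]-5-bromo-7-methoxy-2,3-dihydro-1-benzofuran-3-carboxylate (trans) | COc1cc([C@H]2Oc3c(OC)cc(Br)cc3[C@@H]2C(=O)OC)ccc1OCc1ccccc1 | intermediate
12 | [(2S,3R)-2-[4-(benzyloxy)-3-methoxyphenyl]-5-bromo-7-methoxy-2,3-dihydro-1-benzofuran-3-yl]methanol | COc1cc([C@H]2Oc3c(OC)cc(Br)cc3[C@@H]2CO)ccc1OCc1ccccc1 | intermediate
13 | tert-butyl{[(2S,3R)-2-[4-(benzyloxy)-3-methoxyphenyl]-5-bromo-7-methoxy-2,3-dihydro-1-benzofuran-3-yl]methoxy}dimethylsilane | COc1cc([C@H]2Oc3c(OC)cc(Br)cc3[C@@H]2CO[Si](C)(C)C(C)(C)C)ccc1OCc1ccccc1 | intermediate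
14 | C5 aryllithium derived from 13 | COc1cc([C@H]2Oc3c(OC)cc([Li])cc3[C@@H]2CO[Si](C)(C)C(C)(C)C)ccc1OCc1ccccc1 | intermediate
15 | (2S,3R)-2-[4-(benzyloxy)-3-methoxyphenyl]-3-{[(tert-butyldimethylsilyl)oxy]methyl}-7-methoxy-2,3-dihydro-1-benzofuran-5-carbaldehyde | COc1cc([C@H]2Oc3c(OC)cc(C=O)cc3[C@@H]2CO[Si](C)(C)C(C)(C)C)ccc1OCc1ccccc1 | intermediate
16 | homovanillic acid | COc1cc(CC(=O)O)ccc1O | starting material
17 | 2-[4-(benzyloxy)-3-methoxyphenyl]acetic acid | COc1cc(CC(=O)O)ccc1OCc1ccccc1 | intermediate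
18 | (4S)-4-benzyl-1,3-oxazolidin-2-one | O=C1N[C@@H](Cc2ccccc2)CO1 | starting material
19 | 2-[4-(benzyloxy)-3-methoxyphenyl]acetic pivalic anhydride | COc1cc(CC(=O)OC(=O)C(C)(C)C)ccc1OCc1ccccc1 | intermediate
20 | (4S)-4-benzyl-3-{2-[4-(benzyloxy)-3-methoxyphenyl]acetyl}-1,3-oxazolidin-2-one | COc1cc(CC(=O)N2[C@@H](Cc3ccccc3)COC2=O)ccc1OCc1ccccc1 | intermediate
21 | (Z)-dibutylboron enolate of 20 | CCCCB(CCCC)O/C(=C\c1ccc(OCc2ccccc2)c(OC)c1)N1[C@@H](Cc2ccccc2)COC1=O | intermediate
22 | dibutylboron aldolate of 23 | COc1cc([C@H]2Oc3c(OC)cc([C@@H](OB(CCCC)CCCC)[C@@H](C(=O)N4[C@@H](Cc5ccccc5)COC4=O)c4ccc(OCc5ccccc5)c(OC)c4)cc3[C@@H]2CO[Si](C)(C)C(C)(C)C)ccc1OCc1ccccc1 | intermediate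
23 | (4S)-4-benzyl-3-[(2S,3S)-2-[4-(benzyloxy)-3-methoxyphenyl]-3-{(2S,3R)-2-[4-(benzyloxy)-3-methoxyphenyl]-3-{[(tert-butyldimethylsilyl)oxy]methyl}-7-methoxy-2,3-dihydro-1-benzofuran-5-yl}-3-hydroxypropanoyl]-1,3-oxazolidin-2-one | COc1cc([C@H]2Oc3c(OC)cc([C@@H](O)[C@@H](C(=O)N4[C@@H](Cc5ccccc5)COC4=O)c4ccc(OCc5ccccc5)c(OC)c4)cc3[C@@H]2CO[Si](C)(C)C(C)(C)C)ccc1OCc1ccccc1 | intermediate
24 | (1S,2R)-2-[4-(benzyloxy)-3-methoxyphenyl]-1-{(2S,3R)-2-[4-(benzyloxy)-3-methoxyphenyl]-3-{[(tert-butyldimethylsilyl)oxy]methyl}-7-methoxy-2,3-dihydro-1-benzofuran-5-yl}propane-1,3-diol | COc1cc([C@H]2Oc3c(OC)cc([C@@H](O)[C@@H](CO)c4ccc(OCc5ccccc5)c(OC)c4)cc3[C@@H]2CO[Si](C)(C)C(C)(C)C)ccc1OCc1ccccc1 | intermediate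
25 | (1S,2R)-2-[4-(benzyloxy)-3-methoxyphenyl]-1-{(2S,3R)-2-[4-(benzyloxy)-3-methoxyphenyl]-3-(hydroxymethyl)-7-methoxy-2,3-dihydro-1-benzofuran-5-yl}propane-1,3-diol | COc1cc([C@H]2Oc3c(OC)cc([C@@H](O)[C@@H](CO)c4ccc(OCc5ccccc5)c(OC)c4)cc3[C@@H]2CO)ccc1OCc1ccccc1 | intermediate
26 | (1S,2R)-1-[(2S,3R)-2-(4-hydroxy-3-methoxyphenyl)-3-(hydroxymethyl)-7-methoxy-2,3-dihydro-1-benzofuran-5-yl]-2-(4-hydroxy-3-methoxyphenyl)propane-1,3-diol | COc1cc([C@H]2Oc3c(OC)cc([C@@H](O)[C@@H](CO)c4ccc(O)c(OC)c4)cc3[C@@H]2CO)ccc1O | target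

Total step count: 16.
Longest linear sequence: 13 steps (step 1 or 2, then 3–10 and 13–16); the imide branch (steps 11 and 12) joins at step 13.

Steps most likely to fail

Step 7. The two enantiotopic C2–H bonds may not be told apart well enough: the ether oxygen sits between two ortho substituents and the C–H bonds are strongly activated, so an early, loose transition state is possible. Carbene dimerisation may also take material. A moderate loss of enantiomeric purity would in any case be removed at step 13, where the adduct of the minor enantiomer of 15 is a diastereomer. The fallback sets out from 11 and comes back at 12; it secures the configuration by separating covalent diastereomers instead of relying on the catalyst. Ester 11 of insufficient enantiomeric purity would be saponified (LiOH, THF/H2O) to (2S,3S)-2-Ar-5-bromo-7-methoxy-2,3-dihydro-1-benzofuran-3-carboxylic acid F1. Acid F1 would be joined through its mixed pivalic anhydride (PivCl, Et3N, then LiCl) to auxiliary 18 to give the N-acyl oxazolidinone F2, which is freed from the diastereomer derived from the (2R,3R) acid by crystallisation or chromatography. LiBH4 in THF/H2O at 0 °C should then reduce F2 directly to alcohol 12 and return 18.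

Step 13. The stabilised arylacetyl enolate may add slowly to the electron-rich aldehyde, and the aldolate may revert (retro-aldol) or epimerise at the acidic aryl-bearing carbon during reaction or oxidative work-up, lowering conversion and syn selectivity. The fallback sets out from 17 and 15 and comes back at 24; it replaces the boron enolate by a chlorotitanium enolate of a thiazolidinethione, whose adduct is cleaved by NaBH4 under milder conditions. Acid 17 would be condensed with (4S)-4-benzyl-1,3-thiazolidine-2-thione (DCC, DMAP, CH2Cl2) to (4S)-4-benzyl-3-(2-Ar-acetyl)-1,3-thiazolidine-2-thione F3. Enolisation with TiCl4, i-Pr2NEt and N-methyl-2-pyrrolidinone in CH2Cl2 and addition of 15 at −78 °C should give, through the non-chelated chair, the syn adduct of the same sense, the N-acyl thiazolidinethione aldol F4. NaBH4 in THF/EtOH at 0 °C would displace the auxiliary and give diol 24.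

Step 14. The lithium aldolate may undergo base-induced retro-aldol, or the α-aryl centre may epimerise, before hydride reaches the imide carbonyl. The fallback sets out from 23 and comes back at 25; it caps the carbinol before reduction so that no aldolate can form. Adduct 23 would be silylated (TESOTf, 2,6-lutidine, CH2Cl2, −78 °C) to the triethylsilyl ether F5. LiBH4 in THF/MeOH at 0 °C would then reduce off the auxiliary to the primary alcohol F6, and the TBAF conditions of step 15 would remove both silyl groups to give 25.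

Further compounds
F1 | step 7 | (2S,3S)-2-[4-(benzyloxy)-3-methoxyphenyl]-5-bromo-7-methoxy-2,3-dihydro-1-benzofuran-3-carboxylic acid | COc1cc([C@H]2Oc3c(OC)cc(Br)cc3[C@@H]2C(=O)O)ccc1OCc1ccccc1
F2 | step 7 | (4S)-4-benzyl-3-{[(2S,3S)-2-[4-(benzyloxy)-3-methoxyphenyl]-5-bromo-7-methoxy-2,3-dihydro-1-benzofuran-3-yl]carbonyl}-1,3-oxazolidin-2-one | COc1cc([C@H]2Oc3c(OC)cc(Br)cc3[C@@H]2C(=O)N2[C@@H](Cc3ccccc3)COC2=O)ccc1OCc1ccccc1
F3 | step 13 | (4S)-4-benzyl-3-{2-[4-(benzyloxy)-3-methoxyphenyl]acetyl}-1,3-thiazolidine-2-thione | COc1cc(CC(=O)N2[C@@H](Cc3ccccc3)CSC2=S)ccc1OCc1ccccc1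
F4 | step 13 | (2S,3S)-syn aldol adduct of F3 with 15 (thiazolidinethione analogue of 23) | COc1cc([C@H]2Oc3c(OC)cc([C@@H](O)[C@@H](C(=O)N4[C@@H](Cc5ccccc5)CSC4=S)c4ccc(OCc5ccccc5)c(OC)c4)cc3[C@@H]2CO[Si](C)(C)C(C)(C)C)ccc1OCc1ccccc1
F5 | step 14 | O-triethylsilyl ether of aldol adduct 23 | COc1cc([C@H]2Oc3c(OC)cc([C@@H](O[Si](CC)(CC)CC)[C@@H](C(=O)N4[C@@H](Cc5ccccc5)COC4=O)c4ccc(OCc5ccccc5)c(OC)c4)cc3[C@@H]2CO[Si](C)(C)C(C)(C)C)ccc1OCc1ccccc1
F6 | step 14 | (2R,3S)-2-Ar-3-(triethylsilyloxy)-3-{(2S,3R)-2-Ar-3-[(tert-butyldimethylsilyloxy)methyl]-7-methoxy-2,3-dihydro-1-benzofuran-5-yl}propan-1-ol | COc1cc([C@H]2Oc3c(OC)cc([C@@H](O[Si](CC)(CC)CC)[C@@H](CO)c4ccc(OCc5ccccc5)c(OC)c4)cc3[C@@H]2CO[Si](C)(C)C(C)(C)C)ccc1OCc1ccccc1
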